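The plan removes C12 from the trans-fused α-methylene-γ-butyrolactone (ring C7–C8–O8–C12–C11). C12 is bonded only to C11, to O8 and to its own oxygen, so it can enter as carbon monoxide. A single palladium-catalysed operation couples the C11 enol triflate, CO and the equatorial 8α-hydroxyl. It forms C11–C12 and C12–O8 and closes the lactone with the exocyclic methylene (C13) already present. The precursor is a hexasubstituted cyclohexane with the C11 triflate on C7, 6β-isobutyrate, C5 isopropenyl, C10 methyl and vinyl, and a free 8α,9α-diol. O9 needs no protection because it lies 1,3-trans to C11. (−)-Quinic acid supplies the ring, O8 and O9.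

Key step: step 21

Convention: elemane locants of the target are used for every compound (ring C5–C6–C7–C8–C9–C10; C1/C2 on C10, C14 = methyl on C10, C3/C4/C15 on C5, C11–C13 on C7); β is the ring face that carries C14 and α is the opposite face.

Step 1
Reactants: 1 (−)-quinic acid
Product: 2 quinide acetonide (acetonide on the future O8/O9, γ-lactone from the carboxyl group to the future 10β-oxygen)
Conditions: 2,2-dimethoxypropane, TsOH·H2O (cat.), acetone, reflux
Reagents that add atoms: 2,2-dimethoxypropane, COC(C)(C)OC
Why: Acid-catalysed acetalisation takes the only cis-vicinal diol while the syn carboxyl/hydroxyl pair lactonises, a standard protection that creates no stereocentre and keeps the two centres that become C8 and C9.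

Step 2
Reactants: 2 quinide acetonide
Product: 3 acetonide triol (6α-OH, 6β-CH2OH, 10β-OH)
Conditions: NaBH4, EtOH, 0 °C to rt
Reagents that add atoms: none
Why: Hydride reduction of the activated α-hydroxy γ-lactone should stop at the primary alcohol and leave the acetonide untouched.

Step 3
Reactants: 3 acetonide triol
Product: 4 10β-hydroxy-8α,9α-(isopropylidenedioxy)cyclohexan-6-one
Conditions: NaIO4, H2O, pH 7 buffer, 0 °C
Reagents that add atoms: none
Why: Malaprade glycol cleavage of the tertiary carbinol/CH2OH pair expels the former carboxyl carbon as formaldehyde and unveils the C6 ketone.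

Step 4
Reactants: 4 10β-hydroxy ketone
Product: 6 enone (3aR,7aS)-2,2-dimethyl-3a,7a-dihydro-1,3-benzodioxol-5(4H)-one (C6 ketone, C5=C10), via mesylate 5 (not isolated)
Conditions: MsCl, Et3N, CH2Cl2, 0 °C
Reagents that add atoms: methanesulfonyl chloride, CS(=O)(=O)Cl (atoms kept only in 5)
Why: Mesylation of the β-hydroxy ketone is followed by E1cB loss of mesylate under Et3N, whereas the much poorer acetal leaving group at C8 should stay in place.

Step 5
Reactants: 6 enone
Product: 7 5-iodo enone
Conditions: I2, pyridine, CH2Cl2, 0 °C to rt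
Reagents that add atoms: iodine, [I][I]
Why: α-Iodination of an enone by the addition–iodination–elimination sequence (pyridine as Baylis–Hillman-type carrier) functionalises C5 regiospecifically.

Step 6
Reactants: 7 5-iodo enone; 8 tributyl(isopropenyl)stannane
Product: 9 5-isopropenyl enone
Conditions: Pd2(dba)3 (cat.), AsPh3, CuI (cat.), NMP, rt
Reagents that add atoms: none
Why: Stille coupling of an α-iodoenone forms C5–C4 under neutral conditions, so the base-sensitive β-alkoxy ketone sees no base.

Step 7
Reactants: 9 5-isopropenyl enone; 10 vinylmagnesium bromide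
Product: 11 trimethylsilyl enol ether (C5=C6–OSiMe3, 10β-vinyl)
Conditions: CuBr·SMe2 (cat.), Me3SiCl, THF, −78 °C
Reagents that add atoms: chlorotrimethylsilane, C[Si](C)(C)Cl
Why: Copper-catalysed, silyl chloride-accelerated 1,4-addition attacks C10 anti to the C9–O bond and the enolate is trapped on oxygen, and the new C10 centre is erased again in step 8.

Step 8
Reactants: 11 silyl enol ether
Product: 12 5-isopropenyl-10-vinyl trienone
Conditions: Pd(OAc)2 (1 equiv), MeCN, rt
Reagents that add atoms: none
Why: Saegusa–Ito dehydrogenation through the oxa-π-allyl complex of divalent palladium and loss of the doubly allylic H10 restores the enone, as it does for other fully substituted silyl enol ethers.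

Step 9
Reactants: 12 trienone
Product: 13 5-isopropenyl-10-[2-(phenylselanyl)ethyl] enone
Conditions: PhSeH, Et3N (cat.), CH2Cl2, 0 °C
Reagents that add atoms: benzeneselenol, [SeH]c1ccccc1
Why: The soft selenol adds 1,6 to the terminal vinyl carbon (selena-Michael addition, the analogue of thiol additions to steroidal dienones) and reconjugation gives the enone, which masks the vinyl group so that the cuprate of step 10 can only add 1,4.

Step 10
Reactants: 13 selenide enone; 14 methyllithium
Product: 15 ketone with 10β-methyl, 10α-[2-(phenylselanyl)ethyl] and 5β-isopropenyl (H5α)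
Conditions: Me2CuLi (from MeLi and CuI), Et2O, −30 to 0 °C; aq NH4Cl
Reagents that add atoms: none
Why: Gilman conjugate addition to a fully substituted enone (the reaction type known from pulegone) should deliver methyl axially on the β face, anti to the axial C9–O bond, and axial protonation of the enolate from the α face sets the C5 isopropenyl group equatorial, which is also the thermodynamic outcome.

Step 11
Reactants: 15 selenide ketone
Product: 17 10β-methyl-10α-vinyl-5β-isopropenyl ketone, via selenoxide 16 (not isolated)
Conditions: mCPBA (1 equiv), CH2Cl2, −78 °C; then i-Pr2NH, 40 °C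
Reagents that add atoms: 3-chloroperbenzoic acid, OOC(=O)c1cccc(Cl)c1 (oxygen kept only in 16)
Why: Selenium is oxidised far faster than the isopropenyl group at −78 °C, and selenoxide syn elimination of the primary selenoxide regenerates the C10 vinyl group without touching a stereocentre.

Step 12
Reactants: 17 vinyl ketone; 18 acetaldehyde
Product: 20 7β-[1-(triethylsilyloxy)ethyl] ketone (anti aldol), via lithium aldolate 19 (not isolated)
Conditions: LiN(i-Pr)2, THF, −78 °C; MeCHO; then Et3SiOTf, −78 to −30 °C
Reagents that add atoms: triethylsilyl triflate, CC[Si](CC)(CC)OS(=O)(=O)C(F)(F)F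
Why: Kinetic deprotonation takes the unhindered C7 methylene, the equatorial C8–O bond is orthogonal to the enolate π system so β-elimination should be slow at −78 °C, and the lithium aldol addition on the convex β face through a Zimmerman–Traxler chair gives the equatorial anti adduct, which is silylated at once to block retro-aldol and whose carbinol centre disappears in step 16.

Step 13
Reactants: 20 silyl aldol ketone
Product: 21 6β-alcohol
Conditions: LiAlH4, Et2O, −78 to 0 °C
Reagents that add atoms: none
Why: In this hydride reduction the β face of the C6 ketone is screened by the syn-axial C10 methyl group (the behaviour of 6-oxo steroids), so attack from the α face should give the axial 6β-alcohol.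

Step 14
Reactants: 21 6β-alcohol
Product: 22 6β-OTBS, 11-OTES bis-silyl ether
Conditions: t-BuMe2SiOTf, 2,6-lutidine, CH2Cl2, 0 °C to rt
Reagents that add atoms: tert-butyldimethylsilyl triflate, CC(C)(C)[Si](C)(C)OS(=O)(=O)C(F)(F)F
Why: Silyl triflate/lutidine silylation copes with the hindered axial alcohol and installs a β-oxygen substituent that is a poor leaving group for the enolisation of step 17.

Step 15
Reactants: 22 bis-silyl ether
Product: 23 11-alcohol (6β-OTBS kept)
Conditions: PPTS (cat.), MeOH/CH2Cl2, 0 °C
Reagents that add atoms: none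
Why: Acid-catalysed methanolysis removes the triethylsilyl ether much faster than the hindered tert-butyldimethylsilyl ether or the acetonide (standard differentiation of the two silyl groups).

Step 16
Reactants: 23 11-alcohol
Product: 24 C11 methyl ketone (7β-acetyl, 6β-OTBS, acetonide)
Conditions: Dess–Martin periodinane, pyridine, CH2Cl2, rt
Reagents that add atoms: none
Why: Dess–Martin oxidation under buffered conditions gives the methyl ketone without epimerising the equatorial C7 centre or expelling a β-oxygen substituent.

Step 17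
Reactants: 24 methyl ketone; 25 N-phenylbis(trifluoromethanesulfonimide)
Product: 26 C11 enol triflate (6β-OTBS, acetonide)
Conditions: KN(SiMe3)2 added to 24 and 25, THF, −78 °C
Reagents that add atoms: none
Why: Kinetic enol triflate formation removes a methyl proton and traps the terminal enolate on oxygen, and because O6 is still a silyl ether there is no ester for the enolate to attack and no good leaving group anti to H7.

Step 18
Reactants: 26 silyl-protected enol triflate
Product: 27 6β-hydroxy enol triflate
Conditions: HF·pyridine, pyridine, THF, 0 °C to rt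
Reagents that add atoms: none
Why: Fluoride-mediated desilylation with buffered HF·pyridine frees O6 while vinyl triflate and acetonide should survive.

Step 19
Reactants: 27 6β-hydroxy enol triflate; 28 isobutyryl chloride
Product: 29 6β-isobutyrate enol triflate acetonide
Conditions: DMAP, pyridine, CH2Cl2, 40 °C
Reagents that add atoms: none
Why: DMAP-catalysed acyl transfer esterifies the only free hydroxyl under weakly basic conditions that a vinyl triflate tolerates.

Step 20
Reactants: 29 isobutyrate acetonide
Product: 30 8α,9α-dihydroxy C11 enol triflate 6β-isobutyrate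
Conditions: AcOH/H2O 4:1, 45 °C
Reagents that add atoms: none
Why: Acetal hydrolysis in aqueous acetic acid opens the cis-fused acetonide and is too mild to affect the vinyl triflate, the ester or the alkenes.

Step 21
Reactants: 30 dihydroxy enol triflate; 31 carbon monoxide
Product: 32 9α-hydroxy 8α,12-olide (α-methylene-γ-lactone, C5 isopropenyl, C10 vinyl, 6β-isobutyrate)
Conditions: Pd(PPh3)4 (10 mol %), CO (1 atm), n-Bu3N, MeCN, 65 °C
Reagents that add atoms: none
Why: Zerovalent palladium inserts into the C11–OTf bond, CO migrates into the vinyl–palladium bond, the 8α-hydroxyl attacks the acyl-palladium carbon, and n-Bu3N takes up TfOH as the catalyst is released. This is the known carbonylative lactonisation of hydroxy vinyl triflates and halides that gives butenolides and α-methylene lactones. The γ-lactone closes by 5-exo-trig attack of O8 on C12, and its trans fusion follows from the diequatorial C7–C11 and C8–O8 bonds fixed in steps 1 and 12, so no stereocentre is created. Selectivity for C11 over the vinyl and isopropenyl groups rests on the C–OTf bond, the only site open to oxidative addition, and the CO atmosphere should outrun Heck-type insertion. Among the oxygens, O6 is blocked as the isobutyrate, and the axial 9α-hydroxyl is 1,3-trans to C11 and could only form a bridged δ-lactone that the chair cannot reach. Leaving O9 bare also avoids a silyl group that could migrate between the cis-vicinal O9 and O8 under the basic conditions.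

Step 22
Reactants: 32 lactone
Product: 33 15-hydroxy lactone (C5–C(=CH2)CH2OH)
Conditions: SeO2 (cat.), t-BuOOH, CH2Cl2, rt
Reagents that add atoms: tert-butyl hydroperoxide, CC(C)(C)OO
Why: Riley allylic oxidation (ene reaction, then [2,3]-shift) attacks the only electron-rich alkene that has allylic hydrogens and prefers its methyl group to the hindered C5 methine, since the C10 vinyl group has no allylic hydrogen and the lactone methylene is electron-poor.

Step 23
Reactants: 33 allylic alcohol
Product: 34 enal (C5–C(=CH2)CHO)
Conditions: MnO2, CH2Cl2, rt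
Reagents that add atoms: none
Why: MnO2 oxidation is selective for the primary allylic alcohol, so the saturated secondary 9α-hydroxyl should remain.

Step 24
Reactants: 34 enal
Product: 35 target CNP0496100.1
Conditions: VO(acac)2 (cat.), t-BuOOH, CH2Cl2, 0 °C to rt
Reagents that add atoms: tert-butyl hydroperoxide, CC(C)(C)OO
Why: Vanadium-catalysed hydroxyl-directed epoxidation of a homoallylic alcohol reaches the only electron-rich alkene left, and the axial 9α-vanadate, gauche to the equatorial vinyl group, should deliver oxygen to the face exposed in the rotamer whose =CH2 eclipses C10–C5, which gives the (1R)-oxirane.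

Compound list
1 | (−)-quinic acid | O[C@@]1(C(=O)O)C[C@@H](O)[C@@H](O)[C@H](O)C1 | starting material
2 | quinide acetonide | CC1(C)O[C@@H]2C[C@]3(O)C[C@@H](OC3=O)[C@@H]2O1 | intermediate
3 | acetonide triol (6α-OH, 6β-CH2OH, 10β-OH) | CC1(C)O[C@@H]2C[C@@](O)(CO)C[C@@H](O)[C@@H]2O1 | intermediate
4 | 10β-hydroxy-8α,9α-(isopropylidenedioxy)cyclohexan-6-one | CC1(C)O[C@@H]2CC(=O)C[C@@H](O)[C@@H]2O1 | intermediate
5 | 10β-mesylate of 4 | CC1(C)O[C@@H]2CC(=O)C[C@@H](OS(C)(=O)=O)[C@@H]2O1 | intermediate
6 | enone (3aR,7aS)-2,2-dimethyl-3a,7a-dihydro-1,3-benzodioxol-5(4H)-one | CC1(C)O[C@@H]2CC(=O)C=C[C@@H]2O1 | intermediate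
7 | 5-iodo enone | CC1(C)O[C@@H]2CC(=O)C(I)=C[C@@H]2O1 | intermediate
8 | tributyl(isopropenyl)stannane | CCCC[Sn](CCCC)(CCCC)C(C)=C | starting material
9 | 5-isopropenyl enone | CC1(C)O[C@@H]2CC(=O)C(C(C)=C)=C[C@@H]2O1 | intermediate
10 | vinylmagnesium bromide | C=C[Mg]Br | starting material
11 | trimethylsilyl enol ether, 10β-vinyl | CC1(C)O[C@@H]2CC(O[Si](C)(C)C)=C(C(C)=C)[C@@H](C=C)[C@@H]2O1 | intermediate
12 | 5-isopropenyl-10-vinyl trienone | CC1(C)O[C@@H]2CC(=O)C(C(C)=C)=C(C=C)[C@@H]2O1 | intermediate
13 | 5-isopropenyl-10-[2-(phenylselanyl)ethyl] enone | CC1(C)O[C@@H]2CC(=O)C(C(C)=C)=C(CC[Se]c3ccccc3)[C@@H]2O1 | intermediate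
14 | methyllithium | [Li]C | starting material
15 | 10β-methyl-10α-[2-(phenylselanyl)ethyl]-5β-isopropenyl ketone | CC1(C)O[C@@H]2CC(=O)[C@@H](C(C)=C)[C@](C)(CC[Se]c3ccccc3)[C@@H]2O1 | intermediate
16 | selenoxide of 15 | CC1(C)O[C@@H]2CC(=O)[C@@H](C(C)=C)[C@](C)(CC[Se](=O)c3ccccc3)[C@@H]2O1 | intermediate
17 | 10β-methyl-10α-vinyl-5β-isopropenyl ketone | CC1(C)O[C@@H]2CC(=O)[C@@H](C(C)=C)[C@](C)(C=C)[C@@H]2O1 | intermediate
18 | acetaldehyde | CC=O | starting material
19 | lithium aldolate (7β side chain, anti) | CC1(C)O[C@@H]2[C@@H]([C@H](C)O[Li])C(=O)[C@@H](C(C)=C)[C@](C)(C=C)[C@@H]2O1 | intermediate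
20 | 7β-[1-(triethylsilyloxy)ethyl] ketone | CC1(C)O[C@@H]2[C@@H]([C@H](C)O[Si](CC)(CC)CC)C(=O)[C@@H](C(C)=C)[C@](C)(C=C)[C@@H]2O1 | intermediate
21 | 6β-alcohol | CC1(C)O[C@@H]2[C@@H]([C@H](C)O[Si](CC)(CC)CC)[C@@H](O)[C@@H](C(C)=C)[C@](C)(C=C)[C@@H]2O1 | intermediate
22 | 6β-OTBS, 11-OTES bis-silyl ether | CC1(C)O[C@@H]2[C@@H]([C@H](C)O[Si](CC)(CC)CC)[C@@H](O[Si](C)(C)C(C)(C)C)[C@@H](C(C)=C)[C@](C)(C=C)[C@@H]2O1 | intermediate
23 | 11-alcohol, 6β-OTBS | CC1(C)O[C@@H]2[C@@H]([C@H](C)O)[C@@H](O[Si](C)(C)C(C)(C)C)[C@@H](C(C)=C)[C@](C)(C=C)[C@@H]2O1 | intermediate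
24 | C11 methyl ketone, 6β-OTBS | CC1(C)O[C@@H]2[C@@H](C(C)=O)[C@@H](O[Si](C)(C)C(C)(C)C)[C@@H](C(C)=C)[C@](C)(C=C)[C@@H]2O1 | intermediate
25 | N-phenylbis(trifluoromethanesulfonimide) | O=S(=O)(N(c1ccccc1)S(=O)(=O)C(F)(F)F)C(F)(F)F | starting material
26 | C11 enol triflate, 6β-OTBS, acetonide | CC1(C)O[C@@H]2[C@@H](C(=C)OS(=O)(=O)C(F)(F)F)[C@@H](O[Si](C)(C)C(C)(C)C)[C@@H](C(C)=C)[C@](C)(C=C)[C@@H]2O1 | intermediate
27 | C11 enol triflate, 6β-OH, acetonide | CC1(C)O[C@@H]2[C@@H](C(=C)OS(=O)(=O)C(F)(F)F)[C@@H](O)[C@@H](C(C)=C)[C@](C)(C=C)[C@@H]2O1 | intermediate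
28 | isobutyryl chloride | CC(C)C(Cl)=O | starting material
29 | C11 enol triflate, 6β-isobutyrate, acetonide | CC1(C)O[C@@H]2[C@@H](C(=C)OS(=O)(=O)C(F)(F)F)[C@@H](OC(=O)C(C)C)[C@@H](C(C)=C)[C@](C)(C=C)[C@@H]2O1 | intermediate
30 | 8α,9α-dihydroxy C11 enol triflate 6β-isobutyrate | O[C@@H]1[C@@H](C(=C)OS(=O)(=O)C(F)(F)F)[C@@H](OC(=O)C(C)C)[C@@H](C(C)=C)[C@](C)(C=C)[C@@H]1O | intermediate
31 | carbon monoxide | [C-]#[O+] | starting material
32 | 9α-hydroxy α-methylene 8α,12-olide with C5 isopropenyl and C10 vinyl | C=C1C(=O)O[C@@H]2[C@@H]1[C@@H](OC(=O)C(C)C)[C@@H](C(C)=C)[C@](C)(C=C)[C@@H]2O | intermediate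
33 | 15-hydroxy lactone | C=C1C(=O)O[C@@H]2[C@@H]1[C@@H](OC(=O)C(C)C)[C@@H](C(=C)CO)[C@](C)(C=C)[C@@H]2O | intermediate
34 | enal lactone | C=C1C(=O)O[C@@H]2[C@@H]1[C@@H](OC(=O)C(C)C)[C@@H](C(=C)C=O)[C@](C)(C=C)[C@@H]2O | intermediate
35 | CNP0496100.1 | C=C1C(=O)O[C@@H]2[C@@H]1[C@@H](OC(=O)C(C)C)[C@@H](C(=C)C=O)[C@](C)([C@@H]1CO1)[C@@H]2O | target

Total step count: 24. Longest linear sequence: 24 steps (1 to 35).

Steps most likely to fail

Step 10. The cuprate may engage the fully substituted, γ-oxygenated enone too slowly, so that enolisation or decay of the reagent takes over. The fallback sets out from 13 and brings in the methyl carbon in two stages.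
- Methylene transfer with dimethylsulfoxonium methylide (Me3S(O)I, NaH, DMSO; Corey–Chaykovsky cyclopropanation) from the β face, anti to the acetonide, gives the 5β,10β-methano ketone F1.
- Single-electron reduction with SmI2 (THF/HMPA, t-BuOH) cleaves the external C5–CH2 bond, which overlaps best with the ketyl. This turns the methylene into C14, and α-face protonation of the samarium enolate comes back to the route at 15.

Step 21. Capture of the acyl-palladium intermediate by the hindered secondary hydroxyl may be slower than its interception by traces of water or by a second molecule, which would divert material into acid or oligomeric ester. The fallback sets out from 29 and separates the two bond formations.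
- Intermolecular methoxycarbonylation (Pd(OAc)2, PPh3, CO, MeOH, Et3N, DMF) gives the methyl acrylate acetonide F2.
- Aqueous acetic acid removes the acetonide to give the dihydroxy ester F3.
- Acid-catalysed transesterification by O8 (PPTS, benzene, heat) closes the lactone and comes back to the route at 32.

Step 24. Oxygen transfer to a monosubstituted alkene on a quaternary carbon may be slow, and facial selectivity between the two vinyl rotamers may be poor. The fallback sets out from 34 and does not rely on substrate direction.
- mCPBA/NaHCO3 in CH2Cl2 epoxidises the vinyl group (the enal and lactone alkenes are too electron-poor) and gives 35 together with the (1S)-oxirane F4.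
- Hydrolytic kinetic resolution follows, using water (0.5 equiv) and Co(salen)(OAc) (trivalent cobalt; salen = N,N′-bis(3,5-di-tert-butylsalicylidene)cyclohexane-1,2-diamine dianion). The catalyst enantiomer is the one matched to the (1S)-oxirane, so F4 is opened to the polar 1,2-diol F5.
- F5 is removed by chromatography, and the sequence comes back to the route at 35.

Further compounds
F1 | step 10 | 5β,10β-methano ketone (cyclopropyl ketone from 13) | CC1(C)O[C@@H]2CC(=O)[C@@]3(C(C)=C)C[C@@]3(CC[Se]c4ccccc4)[C@@H]2O1
F2 | step 21 | methyl acrylate acetonide (C11–CO2Me) | CC1(C)O[C@@H]2[C@@H](C(=C)C(=O)OC)[C@@H](OC(=O)C(C)C)[C@@H](C(C)=C)[C@](C)(C=C)[C@@H]2O1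
F3 | step 21 | 8α,9α-dihydroxy methyl acrylate | O[C@@H]1[C@@H](C(=C)C(=O)OC)[C@@H](OC(=O)C(C)C)[C@@H](C(C)=C)[C@](C)(C=C)[C@@H]1O
F4 | step 24 | (1S)-oxirane, C1 epimer of 35 | C=C1C(=O)O[C@@H]2[C@@H]1[C@@H](OC(=O)C(C)C)[C@@H](C(=C)C=O)[C@](C)([C@H]1CO1)[C@@H]2O
F5 | step 24 | 1,2-diol from F4 | C=C1C(=O)O[C@@H]2[C@@H]1[C@@H](OC(=O)C(C)C)[C@@H](C(=C)C=O)[C@](C)([C@H](O)CO)[C@@H]2O
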